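Reciprocal seconds are the unit for taking over these flasks, which differ in free base.

| flask | electrophile | nucleophile | free base | time |
|---|---|---|---|---|
| ochre | 2.0 mM (fed, over 1.5 s) | 1.50 equiv | 1.20 equiv | 2.5 min |
| violet | 2.0 mM (fed, over 1.5 s) | 1.50 equiv | 4.80 equiv | 2.5 min |
| amber | 2.0 mM (fed, over 1.5 s) | 1.50 equiv | 2.40 equiv | 2.5 min |

1. part of the electrophile that has reacted at the end, ochre
2. part of the electrophile that has reacted at the end, violet
3. part of the electrophile that has reacted at the end, amber
4. what raising the equivalents of free base from its lowest to its highest value here does to the part of the electrophile that has reacted (changes below 5 percentage points count as none) (it rises / it falls / no change)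

    electrophile + nucleophile → acid set free + target (k1 = 75 /M/s)
    nucleophile + acid set free ⇌ protonated nucleophile, settled at all times (K2 = 16000 /M)
    acid set free + free base ⇌ salt of the base, settled at all times (K3 = 2.1 × 10⁷ /M)
    electrophile + target → side product (k4 = 450 /M/s)
    electrophile ⇌ dormant form (K5 = 7.0, k5 = 0.22 /s)

Your electrophile goes to target with nucleophile, and the target is attacked by more electrophile. It also slips into a dormant form at 0.22 /s and returns at 0.0314 /s. Dormant counts as reacted, so what you will find unreacted is free electrophile. I take nucleophile as charged, which gives a pseudo-first-order drain of 0.225 /s, and leave out the attack on target. With a fast drain, the store empties at the return rate; with a slow drain, at drain over 7.0. Joining both ends: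

leak = return × drain / (forward + drain) = 0.0159 /s

That is the leak rate, the part of the dormant store lost for good each second. I reckon the store fills to forward / (forward + drain) = 49.4 %, so by my reckoning it holds at the end:

store × exp(−leak × time) = 4.61 %

Free electrophile stands at return / (forward + drain) = 0.0706 of that, which gives 99.7 % reacted for ochre, 99.7 % for violet and 99.7 % for amber.

Leave the free base alone. Its lowest charge, 2.40 mM, exceeds the 2.0 mM of acid possible, and at the start of ochre the nucleophile's claim on acid is 0.0952 % of the base's, so I expect no change.

The forecast gives 99.8 %, 99.8 % and 99.8 %, each 0.13 percentage points from mine, and no change, since “the three runs behave alike”.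

The flasks give 99.8 %, 99.8 % and 99.8 %: no change.

In ochre, dormant form falls from 11.2 % at 1.25 min to 3.01 % at 2.50 min, a reading of 0.0175 /s against the leak of 0.0159 /s. For violet, the answer has moved by 5 points at 0.339 equiv of nucleophile. The neighbour of ochre with 0.380 equiv has a drain of 0.0570 /s and a leak of 0.006467 /s, so I reckon 3.43 % free electrophile at the end. That neighbour holds 4.5 % free electrophile, with 95.5 % reacted.

The constants used here were set for the occasion; the rest is arithmetic.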